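Ring is what I count in these four flasks, and since the same substrate and activator go into each, the question is what the timing of the addition costs by the end.

| flask | substrate | activator | remark | time |
|---|---|---|---|---|
| delta | 0.30 M | 0.36 M | run made earlier |  |
| alpha | 0.20 M | 0.36 M | run made earlier |  |
| eta | 0.45 M | 0.36 M | run made earlier |  |
| zeta | 0.30 M | 0.54 M | run made earlier |  |
| summer | 0.30 M (fed, over 2.0 min) | 0.360 M | all else is in the flask from the start; the feed brings no volume worth counting | 5.0 min |
| autumn | 0.30 M | 0.360 M (fed, over 2.0 min) | all else is in the flask from the start; the feed brings no volume worth counting | 5.0 min |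
| dawn | 0.30 M (in portions, 4, over 2.0 min) | 0.360 M | first portion at the start, last at 2.0 min | 5.0 min |
| spring | 0.30 M | 0.360 M | everything together at the start | 5.0 min |

| run | time / min | ring / % | substrate / % |
|---|---|---|---|
| delta | 0.417 | 5.4 | 49.3 |
| delta | 0.667 | 10.3 | 36.4 |
| delta | 1.00 | 15.7 | 24.8 |
| delta | 2.00 | 33.9 | 11.2 |
| delta | 3.00 | 46.2 | 5.2 |
| delta | 5.00 | 55.5 | 1.5 |
| alpha | 0.200 | 1.5 | 68.0 |
| alpha | 0.667 | 11.1 | 34.0 |
| alpha | 1.00 | 18.5 | 22.1 |
| alpha | 1.50 | 28.7 | 11.9 |
| alpha | 2.50 | 44.3 | 4.2 |
| alpha | 3.00 | 49.8 | 3.0 |
| eta | 0.250 | 1.2 | 63.5 |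
| eta | 0.417 | 4.4 | 51.4 |
| eta | 0.667 | 9.6 | 38.9 |
| eta | 1.00 | 14.9 | 30.4 |
| eta | 2.00 | 29.6 | 17.5 |
| eta | 3.00 | 38.1 | 12.1 |
| zeta | 0.250 | 3.2 | 50.9 |
| zeta | 0.833 | 17.9 | 16.7 |
| zeta | 1.33 | 28.3 | 6.9 |
| zeta | 2.00 | 42.5 | 3.1 |
| zeta | 3.00 | 52.5 | 0 |

(standard deviation of a reading: 0.5 percentage points)

- the best flask by amount of ring, in percent of the substrate charged; "all alike" if 1.5 percentage points covers them all (summer / autumn / dawn / spring / all alike)
- amount of ring at the end, in percent of the substrate charged, summer
- amount of ring at the end, in percent of the substrate charged, autumn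
- amount of ring at the end, in percent of the substrate charged, dawn
- amount of ring at the end, in percent of the substrate charged, spring



In the delta run, which is spring's recipe, ring gains 0.182 min⁻¹ as a fraction of the charge between 1.00 min and 2.00 min, then 0.123 min⁻¹ over the next interval and 0.0465 min⁻¹ up to 5.00 min, so the rate slows by a factor of 1.48 and then of 2.65. I read the last slowing as a decay with a time constant of 1.54 min, and the rate left at the last reading then adds 3.75% of the charge, which puts the ceiling near 59.2%.

Summer and dawn both hold material back by 1.00 min on average, so I define the delay factor, the ratio by which that mean delay multiplies the climb still open at the end, as the exponential of the delay over the time constant: 1.91. Summer and dawn therefore keep 7.16% open and stand near 52.1%, while I take delta's 55.5% for spring, and that lead of 3.4 percentage points exceeds the margin. Autumn has the same delay with substrate waiting for its activator, and the eta run, with more substrate per activator, lies 8.1 points under delta at 3.00 min, so I take that much off again and say 44.0%.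

The forecast names summer as best, with 58.5% for summer, 50% for autumn, 58% for dawn and 55.5% for spring, and says of fed substrate that “ring arrives later: about 58 at 5 min”.

The flasks give 53.3% for summer, 44.2% for autumn, 52.9% for dawn and 55.8% for spring, so the best is spring.

    substrate + activator → activated form (k = 0.0890 M⁻¹ s⁻¹)
    activated form ⇌ ring (K = 2.20, k = 0.00830 s⁻¹)
    substrate + activated form → open dimer (k = 0.00100 M⁻¹ s⁻¹)
    2 substrate → self-condensation product (k = 0.00860 M⁻¹ s⁻¹)

By 50.0 min ring stands at 63.9% in summer and 61.1% in spring, so the climb between 5.0 min and that later time is greater in summer, by a ratio of 2.03 beside the delay factor of 1.91. The neighbouring flask is autumn with 0.090 M of activator, which is 30.0% of the substrate charge; with activator as the limiting reagent, I scale my whole autumn figure, the delay factor and the deduction from the eta run included, by that share and reckon 13.2%. This neighbour of autumn ends with 8.22% of its own activator charge, 26.7% of its substrate and ring at 16.0%.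

All runs were generated by integration for substances that don't exist.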